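**Retrosynthetic overview**
- Last, the oxygen functions are unmasked: hydrogenation turns a 2‑aryl‑1,4‑benzoquinone into the hydroquinone (ring B) and removes the ring C benzyl ether, then acid removes the ring A MOM ether.
- Key disconnection (new step): both C–C bonds at ring A, the biaryl bond to ring B and the aryl–CH2 bond of the bibenzyl, are cut at once. This leads back to a palladium/norbornene three‑component union of MOM‑protected 2‑iodo‑5‑methoxyphenol, 3‑(benzyloxy)phenethyl bromide and 1,4‑benzoquinone.
- The iodide fixes the regiochemistry: iodine sits ortho to the oxygen and para to OMe, and its only free ortho C–H is where the phenethyl chain must go.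
- No ring is built: rings A, C and B are bought as the iodophenol, 2‑(3‑hydroxyphenyl)ethanol and benzoquinone; the only ring event is the reduction of ring B from quinone to arene in the penultimate step.

Assumption: the target SMILES has no stereodescriptor and no stereocentre, and the tri‑ortho‑substituted biaryl axis (OH, OH, CH2 flanking) is taken as freely rotating at room temperature, so no stereochemical element has to be set.

**Step 1**
Reactants: 1 2‑iodo‑5‑methoxyphenol
Product: 2 1‑iodo‑4‑methoxy‑2‑(methoxymethoxy)benzene
Conditions: MOMCl (1.3 equiv), K2CO3 (2 equiv), acetone, 0 °C to 40 °C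
Reagents that add atoms: chloromethyl methyl ether (COCCl)
Why: Williamson‑type O‑alkylation of the phenoxide by the reactive α‑chloro ether gives a base‑stable MOM acetal that has no aryl C–H bond able to intercept the arylpalladium species of step 4.

**Step 2**
Reactants: 3 2‑(3‑hydroxyphenyl)ethanol
Product: 4 2‑[3‑(benzyloxy)phenyl]ethanol
Conditions: BnBr (1.05 equiv), K2CO3 (1.5 equiv), acetone, reflux
Reagents that add atoms: benzyl bromide (BrCc1ccccc1)
Why: Chemoselective Williamson etherification, since K2CO3 ionises only the phenol and leaves the primary alcohol unalkylated.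

**Step 3**
Reactants: 4 2‑[3‑(benzyloxy)phenyl]ethanol
Product: 5 1‑(benzyloxy)‑3‑(2‑bromoethyl)benzene
Conditions: CBr4 (1.2 equiv), PPh3 (1.25 equiv), CH2Cl2, 0 °C to rt
Reagents that add atoms: carbon tetrabromide (BrC(Br)(Br)Br)
Why: Appel reaction of an unhindered primary alcohol under neutral conditions that leave the benzyl aryl ether untouched.

**Step 4**
Reactants: 2 1‑iodo‑4‑methoxy‑2‑(methoxymethoxy)benzene; 5 1‑(benzyloxy)‑3‑(2‑bromoethyl)benzene (2 equiv); 6 1,4‑benzoquinone (2 equiv)
Product: 7 2‑{2‑[2‑(3‑(benzyloxy)phenyl)ethyl]‑4‑methoxy‑6‑(methoxymethoxy)phenyl}cyclohexa‑2,5‑diene‑1,4‑dione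
Conditions: Pd(OAc)2 (10 mol%), AsPh3 (25 mol%), norbornene (2 equiv), K2CO3 (2.5 equiv), MeCN, 80 °C, 6 added by syringe pump over 6 h
Reagents that add atoms: none
Why: Proposed new method: a Catellani‑type palladium/norbornene ortho C–H alkylation terminated by Heck‑type C–H arylation of a quinone, in which zerovalent palladium inserts into the C–I bond of 2, norbornene carbopalladation and ortho C–H palladation give the aryl–norbornyl palladacycle, primary bromide 5 adds oxidatively to give a tetravalent palladium species whose reductive elimination forms the aryl–CH2 bond, the now 2,6‑disubstituted ring expels norbornene, and the resulting divalent arylpalladium carbopalladates the electron‑poor C=C of 6, after which carbonate‑assisted enolisation to a palladium hydroquinonate and inner‑sphere electron transfer release quinone 7 and zerovalent palladium; the closest known reactions are the Catellani ortho‑alkylation with Heck (acrylate) or Suzuki termination and the addition of arylpalladium species to quinones in boronic acid–quinone couplings, and the design follows from that mechanism (AsPh3 in place of a phosphine, which would add to 6; slow addition of 6 so that norbornene captures the first arylpalladium species; symmetric 6 so that only one regioisomer can form); no stereocentre is formed.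

**Step 5**
Reactants: 7 2‑{2‑[2‑(3‑(benzyloxy)phenyl)ethyl]‑4‑methoxy‑6‑(methoxymethoxy)phenyl}cyclohexa‑2,5‑diene‑1,4‑dione
Product: 9 2‑{2‑[2‑(3‑hydroxyphenyl)ethyl]‑4‑methoxy‑6‑(methoxymethoxy)phenyl}benzene‑1,4‑diol, via benzyl‑protected hydroquinone 8 (not isolated)
Conditions: H2 (1 atm), 10% Pd/C, EtOAc/EtOH 1:1, rt; filtered under argon
Reagents that add atoms: none
Why: Catalytic hydrogenation reduces the quinone to the hydroquinone within minutes and then hydrogenolyses the benzyl aryl ether, while the MOM acetal, the aryl methyl ether and the arenes are inert at 1 atm and rt.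

**Step 6**
Reactants: 9 2‑{2‑[2‑(3‑hydroxyphenyl)ethyl]‑4‑methoxy‑6‑(methoxymethoxy)phenyl}benzene‑1,4‑diol
Product: 10 2‑{2‑hydroxy‑6‑[2‑(3‑hydroxyphenyl)ethyl]‑4‑methoxyphenyl}benzene‑1,4‑diol
Conditions: HCl (3 M in MeOH, 5 equiv), degassed MeOH, 45 °C, argon
Reagents that add atoms: none
Why: Acid‑catalysed acetal methanolysis transfers the methoxymethyl group to the solvent and frees the last phenol, while the aryl methyl ether is stable to HCl/MeOH and the large excess of methanol traps the oxocarbenium ion before it can alkylate the electron‑rich rings.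

**Compound list**
1 | 2‑iodo‑5‑methoxyphenol | COc1ccc(I)c(O)c1 | starting material
2 | 1‑iodo‑4‑methoxy‑2‑(methoxymethoxy)benzene | COCOc1cc(OC)ccc1I | intermediate
3 | 2‑(3‑hydroxyphenyl)ethanol | OCCc1cccc(O)c1 | starting material
4 | 2‑[3‑(benzyloxy)phenyl]ethanol | OCCc1cccc(OCc2ccccc2)c1 | intermediate
5 | 1‑(benzyloxy)‑3‑(2‑bromoethyl)benzene | BrCCc1cccc(OCc2ccccc2)c1 | intermediate
6 | 1,4‑benzoquinone | O=C1C=CC(=O)C=C1 | starting material
7 | 2‑{2‑[2‑(3‑(benzyloxy)phenyl)ethyl]‑4‑methoxy‑6‑(methoxymethoxy)phenyl}cyclohexa‑2,5‑diene‑1,4‑dione | COCOc1cc(OC)cc(CCc2cccc(OCc3ccccc3)c2)c1C1=CC(=O)C=CC1=O | intermediate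
8 | 2‑{2‑[2‑(3‑(benzyloxy)phenyl)ethyl]‑4‑methoxy‑6‑(methoxymethoxy)phenyl}benzene‑1,4‑diol (not isolated) | COCOc1cc(OC)cc(CCc2cccc(OCc3ccccc3)c2)c1-c1cc(O)ccc1O | intermediate
9 | 2‑{2‑[2‑(3‑hydroxyphenyl)ethyl]‑4‑methoxy‑6‑(methoxymethoxy)phenyl}benzene‑1,4‑diol | COCOc1cc(OC)cc(CCc2cccc(O)c2)c1-c1cc(O)ccc1O | intermediate
10 | 2‑{2‑hydroxy‑6‑[2‑(3‑hydroxyphenyl)ethyl]‑4‑methoxyphenyl}benzene‑1,4‑diol | COc1cc(O)c(-c2cc(O)ccc2O)c(CCc2cccc(O)c2)c1 | target

**Step count and risks**
Total steps: 6. Longest linear sequence: 5 steps (3 → 4 → 5 → 7 → 9 → 10; steps 2, 3, 4, 5, 6).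

Step 4 (the proposed new step) is the most likely to fail. Benzoquinone may capture the first arylpalladium iodide before norbornene does, or be degraded by carbonate. The hindered arylpalladium may instead arylate ring C intramolecularly to a 9,10‑dihydrophenanthrene. Bromide 5 may also eliminate to the styrene. The fallback uses known chemistry and sets out from 2 and 5. The established Catellani ortho‑alkylation with Suzuki termination (Pd(OAc)2, PPh3, norbornene, K2CO3, DMF, 90 °C) with commercial 2,5‑dimethoxyphenylboronic acid gives 2‑{2‑[3‑(benzyloxy)phenyl]ethyl}‑2',4,5'‑trimethoxy‑6‑(methoxymethoxy)‑1,1'‑biphenyl F1. Oxidative demethylation of its para‑dimethoxyarene ring with (NH4)2Ce(NO3)6 in MeCN/H2O at 0 °C then gives the quinone, and the route is rejoined at 7.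

Step 5 may fail if the catalyst is poisoned by traces of iodide or arsenic carried over from step 4, or if the debenzylation stalls. The fallback sets out from 7 and avoids hydrogen altogether. Na2S2O4 in THF/H2O reduces only the quinone, so that compound 8 is now isolated. BCl3 with pentamethylbenzene as cation scavenger in CH2Cl2 at −78 °C, quenched with MeOH, then cleaves the benzyl ether and the MOM acetal together while the aryl methyl ether survives. This comes back to the route at 10 and bypasses 9.

Step 6 may fail because the electron‑rich 2,2'‑dihydroxybiaryl can be bridged or alkylated by the formaldehyde equivalent set free in acid, and the hydroquinone can air‑oxidise during the reaction. The fallback changes the protecting group so that no acidic step is needed, and sets out from 1. Benzyl chloromethyl ether with K2CO3 in acetone gives 2‑[(benzyloxy)methoxy]‑1‑iodo‑4‑methoxybenzene F2. Coupling of F2 with 5 and 6 under the step 4 conditions gives 2‑{2‑[(benzyloxy)methoxy]‑6‑[2‑(3‑(benzyloxy)phenyl)ethyl]‑4‑methoxyphenyl}cyclohexa‑2,5‑diene‑1,4‑dione F3. A single hydrogenation (H2, 10% Pd/C, EtOAc/EtOH) reduces the quinone and hydrogenolyses both the benzyl ether and the benzyloxymethyl acetal, coming back to the route directly at 10.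

**Further compounds**
F1 | step 4 | 2‑{2‑[3‑(benzyloxy)phenyl]ethyl}‑2',4,5'‑trimethoxy‑6‑(methoxymethoxy)‑1,1'‑biphenyl | COCOc1cc(OC)cc(CCc2cccc(OCc3ccccc3)c2)c1-c1cc(OC)ccc1OC
F0 | step 5 | none | none
F2 | step 6 | 2‑[(benzyloxy)methoxy]‑1‑iodo‑4‑methoxybenzene | COc1ccc(I)c(OCOCc2ccccc2)c1
F3 | step 6 | 2‑{2‑[(benzyloxy)methoxy]‑6‑[2‑(3‑(benzyloxy)phenyl)ethyl]‑4‑methoxyphenyl}cyclohexa‑2,5‑diene‑1,4‑dione | COc1cc(OCOCc2ccccc2)c(C2=CC(=O)C=CC2=O)c(CCc2cccc(OCc3ccccc3)c2)c1
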